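**Retrosynthetic overview**

1. The bridge bond from the C8 methylene to ring A is made late: an o-quinone methide from the 7-hydroxy-8-(hydroxymethyl)chromanone alkylates the ring A acylphloroglucinol, and BCl3 then frees the chelated C5 hydroxyl.
2. The pyranone (O1, C2, C3, C4) is closed before the bridge, through the only free phenol (future O1) and the only free ring carbon (C4a), by iodination, O-acylation, anionic Fries shift and oxa-Michael addition. No acid is used, so the benzylic ether survives, and no free C4a–H remains to self-condense at the quinone methide stage.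
3. The arene of ring B is built de novo from 3-ethoxy-2-methylcyclobutenone and a benzyloxymethyl siloxyalkyne: bonds C8–C8a and C6–C7 by [2+2] addition, ring closed at C4a–C8a.
4. Ring order: arene of ring B (step 3), then the pyranone (step 6). Ring A is bought as 2-methylphloroglucinol and acylated.
5. Feature: ring B (C4a, C5, C6, C7, C8, C8a) is a hexasubstituted phloroglucinol with methyl on C6 and the bridge carbon on C8. Its oxygens have three roles (O1 on C8a in the pyranone, the ketone-chelated OH on C5, the OH on C7), and the annulation delivers them as free OH, OEt and OTIPS.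

Key step: step 3

Remark: ring B is numbered as a chroman-4-one (O1, C2, C3, C4, C4a, C5 to C8, C8a). The target has no stereocentre. 1-Ethoxyprop-1-yne, benzyl propargyl ether and 2-methylphloroglucinol are taken as purchasable.

**Route**

Step 1
Reactants: 1 acetyl chloride; 2 1-ethoxyprop-1-yne
Product: 4 3-ethoxy-2-methylcyclobut-2-en-1-one, via ketene 3 (not isolated)
Conditions: Et3N, Et2O, 0 → 23 °C, 1 added slowly in excess
Reagents that add atoms: none
Why: Dehydrochlorination of 1 gives ketene 3, which undergoes a ketene–alkoxyalkyne [2+2] cycloaddition in which the methyl-bearing alkyne carbon attacks the ketene carbonyl carbon and the ketene CH2 closes onto the ethoxy-bearing carbon, so methyl sits on C2 and ethoxy on C3.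

Step 2
Reactants: 5 benzyl propargyl ether
Product: 8 {[3-(benzyloxy)prop-1-yn-1-yl]oxy}tri(propan-2-yl)silane, via lithium acetylide 6 (not isolated), via lithium ynolate 7 (not isolated)
Conditions: n-BuLi, THF, −78 °C; LiOOt-Bu (from t-BuOOH and LiN(SiMe3)2), −78 → 0 °C; i-Pr3SiOTf, −78 → 0 °C
Reagents that add atoms: lithium tert-butyl peroxide (from tert-butyl hydroperoxide), CC(C)(C)OO[Li]; triisopropylsilyl trifluoromethanesulfonate, CC(C)[Si](OS(=O)(=O)C(F)(F)F)(C(C)C)C(C)C
Why: The acetylide 6 is oxidised at carbon by the electrophilic oxygen of the lithium peroxide to the ynolate 7 (acetylide oxidation to an ynolate), and the bulky silyl triflate traps 7 on oxygen; the benzyl ether is inert to these reagents at low temperature.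

Step 3
Reactants: 4 3-ethoxy-2-methylcyclobut-2-en-1-one; 8 {[3-(benzyloxy)prop-1-yn-1-yl]oxy}tri(propan-2-yl)silane
Product: 13 2-[(benzyloxy)methyl]-5-ethoxy-4-methyl-3-[(triisopropylsilyl)oxy]phenol, via vinylketene 9 (not isolated), via vinylcyclobutenone 10 (not isolated), via dienylketene 11 (not isolated), via cyclohexadienone 12 (not isolated)
Conditions: PhMe, 8 (1.3 equiv), 110 → 140 °C, sealed tube, Ar
Reagents that add atoms: none
Why: Proposed new method: heating should cleave the C1–C4 bond of 4 in a four-electron electrocyclic opening to the ethoxy-substituted vinylketene 9, whose ketene carbon is attacked by the alkyne carbon of 8 remote from oxygen in a [2+2] cycloaddition to the 4-vinylcyclobutenone 10; a second four-electron opening to the dienylketene 11 and a six-electron electrocyclic closure give the cyclohexadienone 12, which tautomerises to the phenol 13. The closest known reaction is the Danheiser benzannulation of 3-alkyl- and 3-aryl-cyclobutenones with triisopropylsiloxyalkynes to resorcinol monosilyl ethers; the untested element is the vinylogous-ester cyclobutenone, whose ground-state stabilisation should raise the temperature of the first opening but not change its course. Ring B is closed by the six-electron electrocyclisation of 11 (bond C4a–C8a) after the [2+2] step has made the C8–C8a and C6–C7 bonds. No stereocentre is formed. The selectivity needed is regiochemical and is secured by the polarity of the partners: the siloxy group makes the CH2OBn-bearing alkyne carbon the nucleophile and the ketene carbonyl carbon is the only electrophilic site, so the oxygens come out alternating as free OH (C8a), OTIPS (C7) and OEt (C5) with the single ring hydrogen at C4a. A slight excess of 8 over 4 keeps the vinylketene from acylating the product phenol.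

Step 4
Reactants: 13 2-[(benzyloxy)methyl]-5-ethoxy-4-methyl-3-[(triisopropylsilyl)oxy]phenol
Product: 14 2-[(benzyloxy)methyl]-5-ethoxy-6-iodo-4-methyl-3-[(triisopropylsilyl)oxy]phenol
Conditions: NIS, MeCN, 0 °C, dark
Reagents that add atoms: N-iodosuccinimide, O=C1CCC(=O)N1I
Why: Electrophilic aromatic iodination can occur only at the single unsubstituted ring carbon, which is activated by the ortho hydroxyl, the ortho ethoxy and the para siloxy group, and neutral NIS leaves the benzyl and silyl ethers untouched.

Step 5
Reactants: 14 2-[(benzyloxy)methyl]-5-ethoxy-6-iodo-4-methyl-3-[(triisopropylsilyl)oxy]phenol; 15 3-methylbut-2-enoyl chloride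
Product: 16 2-[(benzyloxy)methyl]-5-ethoxy-6-iodo-4-methyl-3-[(triisopropylsilyl)oxy]phenyl 3-methylbut-2-enoate
Conditions: pyridine, DMAP (cat.), CH2Cl2, 0 → 23 °C
Reagents that add atoms: none
Why: DMAP-catalysed O-acylation places the five-carbon acyl unit on the oxygen that becomes O1, and pyridine is too weak a base to divert the acid chloride to a vinylketene.

Step 6
Reactants: 16 2-[(benzyloxy)methyl]-5-ethoxy-6-iodo-4-methyl-3-[(triisopropylsilyl)oxy]phenyl 3-methylbut-2-enoate
Product: 19 8-[(benzyloxy)methyl]-5-ethoxy-2,2,6-trimethyl-7-[(triisopropylsilyl)oxy]chroman-4-one, via aryllithium 17 (not isolated), via hydroxyaryl enone 18 (not isolated)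
Conditions: n-BuLi, THF, −78 → 0 °C; H2O; then DBU (cat.), CH2Cl2, 23 °C
Reagents that add atoms: none
Why: Iodine–lithium exchange outruns attack of n-BuLi on the doubly ortho-substituted ester, the aryllithium 17 takes the acyl group from the neighbouring oxygen (anionic Fries rearrangement), and the phenol 18 adds to the β,β-dimethyl enone in a 6-endo oxa-Michael closure that can only use O1 because the oxygen on C5 is an ethyl ether.

Step 7
Reactants: 19 8-[(benzyloxy)methyl]-5-ethoxy-2,2,6-trimethyl-7-[(triisopropylsilyl)oxy]chroman-4-one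
Product: 20 5-ethoxy-8-(hydroxymethyl)-2,2,6-trimethyl-7-[(triisopropylsilyl)oxy]chroman-4-one
Conditions: H2 (1 atm), 10% Pd/C, NaHCO3 (solid), EtOAc, 23 °C
Reagents that add atoms: none
Why: Catalytic hydrogenolysis should cleave the O–CH2Ph bond from the unhindered phenyl side, because the hexasubstituted arylmethyl side cannot lie flat on palladium, has no free ortho phenol while O7 is silylated, and is kept from ionising by the hydrogencarbonate.

Step 8
Reactants: 20 5-ethoxy-8-(hydroxymethyl)-2,2,6-trimethyl-7-[(triisopropylsilyl)oxy]chroman-4-one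
Product: 21 5-ethoxy-7-hydroxy-8-(hydroxymethyl)-2,2,6-trimethylchroman-4-one
Conditions: Bu4NF, AcOH (1:1), THF, 0 °C
Reagents that add atoms: none
Why: Fluoride-mediated desilylation cleaves the aryl silyl ether, which is activated by the para ketone, and the acetic acid buffer protonates the phenoxide before it can expel hydroxide from the neighbouring CH2OH.

Step 9
Reactants: 22 2-methylphloroglucinol; 23 2-methylpropanoyl chloride
Product: 24 2-methyl-1-(2,4,6-trihydroxy-3-methylphenyl)propan-1-one
Conditions: AlCl3, PhNO2, 23 → 60 °C; then 1 M HCl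
Reagents that add atoms: none
Why: Friedel–Crafts acylation takes place at one of the two equivalent free carbons of the triol, and the first acyl group deactivates the ring enough to stop at mono-acylation with one equivalent of 23.

Step 10
Reactants: 21 5-ethoxy-7-hydroxy-8-(hydroxymethyl)-2,2,6-trimethylchroman-4-one; 24 2-methyl-1-(2,4,6-trihydroxy-3-methylphenyl)propan-1-one
Product: 26 5-ethoxy-7-hydroxy-2,2,6-trimethyl-8-{[2,4,6-trihydroxy-3-methyl-5-(2-methylpropanoyl)phenyl]methyl}chroman-4-one, via o-quinone methide 25 (not isolated)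
Conditions: TsOH·H2O (10 mol%), 1,4-dioxane, 50 °C, 24 in excess
Reagents that add atoms: none
Why: Acid-catalysed loss of water from the o-hydroxybenzyl alcohol gives the o-quinone methide 25, which the only unsubstituted carbon of 24 captures in a Michael-type Friedel–Crafts alkylation; 21 has no free ring carbon and so cannot alkylate itself, and O-alkylation is reversible under the acid.

Step 11
Reactants: 26 5-ethoxy-7-hydroxy-2,2,6-trimethyl-8-{[2,4,6-trihydroxy-3-methyl-5-(2-methylpropanoyl)phenyl]methyl}chroman-4-one
Product: 27 5,7-dihydroxy-2,2,6-trimethyl-8-{[2,4,6-trihydroxy-3-methyl-5-(2-methylpropanoyl)phenyl]methyl}chroman-4-one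
Conditions: BCl3, CH2Cl2, −78 → 0 °C; then H2O
Reagents that add atoms: none
Why: Chelation-directed ether cleavage: BCl3 binds the C4 carbonyl and the peri C5 ether oxygen in a six-membered chelate and chloride removes the ethyl group from that oxonium only, while the low temperature should spare the methylene bridge, the ketones and the pyranone.

**Compound list**

1 | acetyl chloride | CC(Cl)=O | starting material
2 | 1-ethoxyprop-1-yne | CCOC#CC | starting material
3 | ketene (ethenone) | C=C=O | intermediate (not isolated)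
4 | 3-ethoxy-2-methylcyclobut-2-en-1-one | CCOC1=C(C)C(=O)C1 | intermediate
5 | benzyl propargyl ether | C#CCOCc1ccccc1 | starting material
6 | lithium 3-(benzyloxy)prop-1-yn-1-ide | [Li]C#CCOCc1ccccc1 | intermediate (not isolated)
7 | lithium 3-(benzyloxy)prop-1-yn-1-olate | [Li]OC#CCOCc1ccccc1 | intermediate (not isolated)
8 | {[3-(benzyloxy)prop-1-yn-1-yl]oxy}tri(propan-2-yl)silane | CC(C)[Si](OC#CCOCc1ccccc1)(C(C)C)C(C)C | intermediate
9 | 3-ethoxy-2-methylbuta-1,3-dien-1-one (vinylketene) | C=C(OCC)C(C)=C=O | intermediate (not isolated)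
10 | 2-[(benzyloxy)methyl]-4-(1-ethoxyethenyl)-4-methyl-3-[(triisopropylsilyl)oxy]cyclobut-2-en-1-one (racemic) | C=C(OCC)C1(C)C(=O)C(COCc2ccccc2)=C1O[Si](C(C)C)(C(C)C)C(C)C | intermediate (not isolated)
11 | 2-[(benzyloxy)methyl]-5-ethoxy-4-methyl-3-[(triisopropylsilyl)oxy]hexa-1,3,5-trien-1-one (ketene carbon cis to the ethoxyvinyl group across C3=C4) | O=C=C(COCc1ccccc1)/C(O[Si](C(C)C)(C(C)C)C(C)C)=C(C)\C(OCC)=C | intermediate (not isolated)
12 | 2-[(benzyloxy)methyl]-5-ethoxy-4-methyl-3-[(triisopropylsilyl)oxy]cyclohexa-2,4-dien-1-one | O=C1CC(OCC)=C(C)C(O[Si](C(C)C)(C(C)C)C(C)C)=C1COCc1ccccc1 | intermediate (not isolated)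
13 | 2-[(benzyloxy)methyl]-5-ethoxy-4-methyl-3-[(triisopropylsilyl)oxy]phenol | CCOc1cc(O)c(COCc2ccccc2)c(O[Si](C(C)C)(C(C)C)C(C)C)c1C | intermediate
14 | 2-[(benzyloxy)methyl]-5-ethoxy-6-iodo-4-methyl-3-[(triisopropylsilyl)oxy]phenol | CCOc1c(I)c(O)c(COCc2ccccc2)c(O[Si](C(C)C)(C(C)C)C(C)C)c1C | intermediate
15 | 3-methylbut-2-enoyl chloride | CC(C)=CC(Cl)=O | starting material
16 | 2-[(benzyloxy)methyl]-5-ethoxy-6-iodo-4-methyl-3-[(triisopropylsilyl)oxy]phenyl 3-methylbut-2-enoate | CCOc1c(I)c(OC(=O)C=C(C)C)c(COCc2ccccc2)c(O[Si](C(C)C)(C(C)C)C(C)C)c1C | intermediate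
17 | {3-[(benzyloxy)methyl]-6-ethoxy-5-methyl-2-[(3-methylbut-2-enoyl)oxy]-4-[(triisopropylsilyl)oxy]phenyl}lithium | CCOc1c([Li])c(OC(=O)C=C(C)C)c(COCc2ccccc2)c(O[Si](C(C)C)(C(C)C)C(C)C)c1C | intermediate (not isolated)
18 | 1-{3-[(benzyloxy)methyl]-6-ethoxy-2-hydroxy-5-methyl-4-[(triisopropylsilyl)oxy]phenyl}-3-methylbut-2-en-1-one | CCOc1c(C(=O)C=C(C)C)c(O)c(COCc2ccccc2)c(O[Si](C(C)C)(C(C)C)C(C)C)c1C | intermediate (not isolated)
19 | 8-[(benzyloxy)methyl]-5-ethoxy-2,2,6-trimethyl-7-[(triisopropylsilyl)oxy]chroman-4-one | CCOc1c(C)c(O[Si](C(C)C)(C(C)C)C(C)C)c(COCc2ccccc2)c2OC(C)(C)CC(=O)c12 | intermediate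
20 | 5-ethoxy-8-(hydroxymethyl)-2,2,6-trimethyl-7-[(triisopropylsilyl)oxy]chroman-4-one | CCOc1c(C)c(O[Si](C(C)C)(C(C)C)C(C)C)c(CO)c2OC(C)(C)CC(=O)c12 | intermediate
21 | 5-ethoxy-7-hydroxy-8-(hydroxymethyl)-2,2,6-trimethylchroman-4-one | CCOc1c(C)c(O)c(CO)c2OC(C)(C)CC(=O)c12 | intermediate
22 | 2-methylphloroglucinol (2-methylbenzene-1,3,5-triol) | Cc1c(O)cc(O)cc1O | starting material
23 | 2-methylpropanoyl chloride | CC(C)C(Cl)=O | starting material
24 | 2-methyl-1-(2,4,6-trihydroxy-3-methylphenyl)propan-1-one | CC(C)C(=O)c1c(O)cc(O)c(C)c1O | intermediate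
25 | 5-ethoxy-2,2,6-trimethyl-8-methylidene-2,3-dihydrochromene-4,7-dione (o-quinone methide) | CCOC1=C(C)C(=O)C(=C)C2=C1C(=O)CC(C)(C)O2 | intermediate (not isolated)
26 | 5-ethoxy-7-hydroxy-2,2,6-trimethyl-8-{[2,4,6-trihydroxy-3-methyl-5-(2-methylpropanoyl)phenyl]methyl}chroman-4-one | CCOc1c(C)c(O)c(Cc2c(O)c(C)c(O)c(C(=O)C(C)C)c2O)c2OC(C)(C)CC(=O)c12 | intermediate
27 | 5,7-dihydroxy-2,2,6-trimethyl-8-{[2,4,6-trihydroxy-3-methyl-5-(2-methylpropanoyl)phenyl]methyl}chroman-4-one (CNP0186856.0) | Cc1c(O)c(Cc2c(O)c(C)c(O)c3c2OC(C)(C)CC3=O)c(O)c(C(=O)C(C)C)c1O | target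

**Count**

Total steps: 11. Longest linear sequence: 9 steps (1, 3, 4, 5, 6, 7, 8, 10, 11); steps 2 and 9 are side branches.

**Steps most likely to fail**

Step 3 (key step, proposed method). The donor-stabilised cyclobutenone may open only at a temperature at which the siloxyalkyne rearranges by silyl shift to a silylketene, the product phenol may be acylated by the vinylketene, or the 2-(benzyloxymethyl)phenol may lose benzyl alcohol thermally. The fallback uses known chemistry and gives up the de novo arene; it sets out from 22 and 24 and comes back at 27. Compound 22 is heated with 3-methylbut-2-enoic acid in P2O5/MeSO3H (Friedel–Crafts acylation and oxa-Michael closure), which should give 5,7-dihydroxy-2,2,6-trimethylchroman-4-one F1 together with its regioisomer 5,7-dihydroxy-2,2,8-trimethylchroman-4-one F2, to be removed by chromatography. Mannich reaction of F1 with dimethylmethylideneammonium iodide at its only free ring carbon (C8) should give 8-[(dimethylamino)methyl]-5,7-dihydroxy-2,2,6-trimethylchroman-4-one F3. Heating F3 with 24 in dioxane expels dimethylamine to the o-quinone methide 5-hydroxy-2,2,6-trimethyl-8-methylidene-2,3-dihydrochromene-4,7-dione F4, which 24 should capture to give 27 directly. The price is the regioisomer separation that the annulation is designed to avoid.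

Step 10. The o-quinone methide may dimerise or be captured on oxygen, and the acid may exchange aryl groups across the new methylene bridge. The fallback generates the same quinone methide with fluoride and no acid; it sets out from 20 and comes back at 26. Acetylation of 20 (Ac2O, pyridine) should give [5-ethoxy-2,2,6-trimethyl-4-oxo-7-[(triisopropylsilyl)oxy]chroman-8-yl]methyl acetate F5. Treatment of F5 with Bu4NF in THF at 0 to 23 °C in the presence of 24 removes the silyl group; the resulting tetrabutylammonium 8-(acetoxymethyl)-5-ethoxy-2,2,6-trimethyl-4-oxochroman-7-olate F6 should lose acetate at once to 25, which 24 captures to give 26.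

Step 7. Over-reduction may occur: the arylmethyl C–O bond may be hydrogenolysed in place of, or after, the O–benzyl bond, leaving a methyl group on C8. The fallback never frees the benzylic alcohol and uses no hydrogen; it sets out from 19 and comes back at 26. Desilylation of 19 (Bu4NF, AcOH, THF) should give 8-[(benzyloxy)methyl]-5-ethoxy-7-hydroxy-2,2,6-trimethylchroman-4-one F7. Ionisation of its benzylic ether with TsOH·H2O or Sc(OTf)3 in dioxane at 60 to 80 °C in the presence of 24 expels benzyl alcohol, and the quinone methide 25 so formed should give 26.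

**Further compounds**

F1 | step 3 | 5,7-dihydroxy-2,2,6-trimethylchroman-4-one | Cc1c(O)cc2OC(C)(C)CC(=O)c2c1O
F2 | step 3 | 5,7-dihydroxy-2,2,8-trimethylchroman-4-one | Cc1c(O)cc(O)c2C(=O)CC(C)(C)Oc12
F3 | step 3 | 8-[(dimethylamino)methyl]-5,7-dihydroxy-2,2,6-trimethylchroman-4-one | CN(C)Cc1c(O)c(C)c(O)c2C(=O)CC(C)(C)Oc12
F4 | step 3 | 5-hydroxy-2,2,6-trimethyl-8-methylidene-2,3-dihydrochromene-4,7-dione | OC1=C(C)C(=O)C(=C)C2=C1C(=O)CC(C)(C)O2
F5 | step 10 | [5-ethoxy-2,2,6-trimethyl-4-oxo-7-[(triisopropylsilyl)oxy]chroman-8-yl]methyl acetate | CCOc1c(C)c(O[Si](C(C)C)(C(C)C)C(C)C)c(COC(C)=O)c2OC(C)(C)CC(=O)c12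
F6 | step 10 | tetrabutylammonium 8-(acetoxymethyl)-5-ethoxy-2,2,6-trimethyl-4-oxochroman-7-olate | CCOc1c(C)c([O-])c(COC(C)=O)c2OC(C)(C)CC(=O)c12.CCCC[N+](CCCC)(CCCC)CCCC
F7 | step 7 | 8-[(benzyloxy)methyl]-5-ethoxy-7-hydroxy-2,2,6-trimethylchroman-4-one | CCOc1c(C)c(O)c(COCc2ccccc2)c2OC(C)(C)CC(=O)c12
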